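All runs come from a simulation for substances that don't exist.

In a one-step world each free monomer that reacts enters a chain, and I began by holding the winter run against that picture.

- winter: free monomer 38 mM; initiator 1 mol%; run made earlier
- flask: free monomer 19 mM; initiator 1 mol%; time 6.0 d

- winter (time / h: monomer in chains / %, free monomer / %): 1.00: 6.4, 93.8; 2.00: 14.1, 84.9; 2.50: 15.6, 79.8; 4.00: 25.2, 69.4; 6.00: 34.9, 58.9; 10.0: 45.0, 44.9; 15.0: 52.6, 32.2

(standard deviation of a reading: 1 percentage point)

- average number of monomer units in a chain (chains begun, living or dead) at 6.0 d
- part of the free monomer that has reacted at 6.0 d

- the average divides the monomer in chains by the number of chains begun, living and dead together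
- the earlier runs were read with a standard deviation of 1 percentage point
- the earlier runs do not show the number of chains; that part of a forecast is a guess
- no earlier run changes the charge of initiator; that part of a forecast is a guess

The last winter reading seems to contradict itself: 67.8% of the free monomer had reacted after 15.0 h, yet monomer in chains stood at 52.6%. I cleared this up by working with the fraction left. A gap of 15.2% of the charge stood in neither column, so a side loss ran beside the chains. I took the reading at 6.00 h as the mean free monomer, which gave a first-order side constant of 0.0172 h⁻¹. As a rough figure for the flask, I ran that constant over 6.0 d, which reckons 8.40% of the free monomer left.

I guessed that each initiator begins one chain. The full length, one over the loading, is then 100 units: the average chain if the whole charge stood in chains. The average is the full length times the share in chains, so on that guess the last winter reading came to 52.6.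

I also guessed that chains gain on the side loss in proportion to the charge. At half the winter concentration, that gives 1.73 parts in chains per part lost. My reckoning for the flask was therefore an average of 58.1 and 91.6% reacted.

The forecast differed, with an average of 45 and 97.5% reacted, and said that “Death order, side-reaction order and initiator dependence remain uncertain”.

The flask gave an average of 27.2 and 88.4% reacted.

    living end + monomer in chains → dead end (k = 0.0470 M⁻¹ min⁻¹)
    free monomer → uncatalysed product (k = 2.50 × 10⁻⁴ min⁻¹)
    monomer in chains + living end → free monomer + living end, rate k3*[living end] as long as [monomer in chains] is above zero (k = 0.0250 min⁻¹)
    free monomer + living end → monomer in chains + living end, rate k4*[living end]*[free monomer] (k = 4.40 M⁻¹ min⁻¹)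
    free monomer + initiator → living end + monomer in chains (k = 1.10 M⁻¹ min⁻¹)

At 6.00 d, monomer in chains in the flask was being made more slowly than it was used up, each step taken net, at 0.386 of that rate. The flask held 27.2% in chains with 0% of its initiator left, and the full length turns that share into 27.2. A neighbour charged with 32 mM of free monomer at the same loading ended with 54.8% in chains and 0% of its initiator left, so the full length gives 54.8, and that neighbour's average was 54.8.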